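## The problem

The target is a chain of four benzene rings joined by one diaryl ether (ring A to ring B) and two aryl ester links (ring B carboxyl to a ring C oxygen, ring D carboxyl to the neighbouring ring C oxygen). It has no stereocentre, so the difficulty lies in connectivity and hindrance. Every linking atom sits between ortho substituents: the ether oxygen joins C2 of ring A (between CO2Me and OMe) to a ring B carbon next to the carboxyl carbon, and both ester carbonyls belong to 2,6-disubstituted benzoic acids, the ring D one lying between two methyl esters. Ring C is a 5-methylpyrogallol with two different acyl groups on adjacent oxygens and a free hydroxyl beside the central one, so the acyl groups must go on in a defined order and must not migrate. With five esters (two of them aryl esters) and four free phenols, a late step using base, alkoxide, amine or fluoride would invite transesterification or acyl shift, so the last step has to be neutral. The feature that opens the route is ring B: its carboxyl carbon lies between an oxygenated carbon and the ether carbon, with the methyl group opposite. This is C3, C4, C5 and C6 of a 3-carboxy-4-oxy-6-methyl-2-pyranone completed by the two carbons of an aryl ethynyl ether. A second useful feature is local symmetry: the ring D acyl group is symmetric and sits on the central oxygen of a symmetric triol, so the two outer oxygens of ring C are equivalent until ring B is attached.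

## Retrosynthesis

**36 to 35.** The three O–benzyl bonds on rings A, B and D are cut last. Hydrogenolysis is neutral and touches neither the aryl esters nor the free ring C hydroxyl that 35 already carries. Silyl or acyl protection would need fluoride or base at the end.

**35 to 19 and 33.** The ester bond between the ring B carboxyl carbon and the ring C oxygen is cut. The other ester (ring D to ring C) is the more hindered one and is better made early on small compounds. The cut also exposes the symmetric diol 33, whose two hydroxyls are equivalent: one takes the acyl group of 19, the other is the free hydroxyl of the target, so ring C needs no differentiating protection. The forward reaction must stop at mono-acylation and must not move the ring D acyl group.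

**19 to 18, then 18 to 10 and 16 (key disconnection).** The acid 19 comes from its tert-butyl ester 18 by acidolysis. In 18 two C–C bonds of ring B are cut: carboxyl-bearing carbon to ether-bearing carbon, and methyl-bearing carbon to the neighbouring CH. This returns the pyranone 16 (C3 to C6 become four ring B carbons) and the ethynyl ether 10 (two carbons plus the complete ring A), with CO2 lost from the bridged adduct 17. The neighbouring option, an Ullmann or substitution coupling of a ring A phenol with a ring B halide, has to join two carbons that each carry ortho substituents. Here the ether oxygen is already on the alkyne, and the cycloaddition places all four ring B substituents at once. The forward step needs one regiochemistry and enough reactivity from a diene that carries a donor at C4 and a methyl group at C6.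

**10 to 7, 7 to 5 and 6, 5 back to 1.** The C≡C unit is traced to trichloroethylene 6 through the (E)-dichlorovinyl ether 7 (in-flask intermediates 8 and 9). This is a standard two-step route from a phenol to a terminal ynol ether and accepts hindered phenols. The phenol 5 comes from the dihydroxy ester 4 by benzylation of the hydroxyl that is not hydrogen-bonded. Ester 4 comes from acid 3, and 3 from commercial 2-hydroxy-3-methoxybenzoic acid 1 by para-hydroxylation (via 2); both ortho positions of 1 are blocked, so only the para position is open.

**16 to 15, 15 to 11 and 12.** The benzyl ether 16 comes from the hydroxypyranone 15. The ring of 15 is opened at the lactone C–O bond and at the bond between the malonate carbon and C4, giving tert-butyl methyl malonate 11 and the acetylketene source 12 (via 13 and 14). The mixed malonate is chosen so that lactonisation uses the methyl ester and leaves the tert-butyl ester at C3. That ester can later be cleaved by acid beside the ring A methyl ester and the benzyl ethers.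

**33 to 32, 32 to 30, 30 to 28 and 24.** The diol 33 comes from its bis(methoxymethyl) ether 32. In 32 the two methyl ester carbons of ring D are cut from the ring, giving the dibromide 30 (via 31). This order makes the hindered central ester while its neighbours are bromine atoms, which cannot take part in pseudo-chloride or anhydride formation, and brings in the esters afterwards by carbonylation. Ester 30 is cut into acid 28 and phenol 24.

**28 to 26 to 25; 24 to 21 to 20.** Acid 28 comes from the benzyl ether 26 of 3,5-dibromophenol 25 by metalation between the bromine atoms and carboxylation (via 27). Phenol 24 comes from orcinol 20 through its bis(methoxymethyl) ether 21 by metalation between the two ether groups and oxidation (via 22 and 23). The methoxymethyl groups direct that metalation and later come off with acid while the ring D benzyl ether stays.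

## Roads not taken

**Alternative 1:** Ring D would be made by a (3+3) annulation. The cut is at the two ring D bonds between the methyl-ester-bearing carbons and the two CH carbons. Forward, the allyl anion of the mixed aconitate A2, whose central carboxyl is already the ring C aryl ester, would condense with the 2-benzyloxy vinamidinium salt A3 and lose two molecules of dimethylamine to give A1.
- Merits: ring D arises from acyclic material with its most hindered ester already in place, so no esterification of a 2,6-disubstituted acid is needed. A1 is the same compound as 32 of the chosen route and would be reached in fewer steps than the six that lead to 32.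
- Weak points: the aconitate anion is conjugated to an aryl ester and can expel the aryloxide as a vinylketene. The dimethylamine set free can attack that aryl ester. The ambident anion must react at both termini in the right sense. Making A2 requires telling apart the three carboxyl groups of aconitic acid. The strategy does not address the diaryl ether.
- Comparison: this road is shorter for the C–D half if the annulation works. The chosen plan spends its key step on the diaryl ether, which no ester chemistry can relieve, and handles the hindered ester by forming it at the dibromide stage (30) with known reaction types only.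

**Alternative 2:** Ring A would be made by ring expansion of a squarate-derived cyclobutenone. The cut is the ring A bond between the hydroxyl-bearing carbon and the adjacent CH next to the ester carbon. Forward, heating the cyclobutenone A5 would open the four-membered ring to a dienylketene, and 6π-electrocyclisation and tautomerisation would give the A–B diaryl ether A4 with a free ring A phenol.
- Merits: the closure is intramolecular and pericyclic, so it is probably more dependable as a ring-forming event than an intermolecular cycloaddition of a deactivated diene. Ring A emerges with all substituents placed. Benzylation of A4 would give 18, so both roads meet.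
- Weak points: A5 needs a tertiary alkyl aryl ether at the quaternary ring carbon, and attaching a hindered ring B phenoxide there, or building that carbon with the aryloxy group already on it, has no dependable method. The aryloxide can be lost during thermolysis. The squarate has to be reduced by one oxygen to give the ring CH. Ring B must still be made separately with its full substitution pattern.
- Comparison: the key step itself is likely safer than step 8, but its precursor is much harder to reach. The chosen plan draws both partners (10 and 16) from commercial materials in five and two steps.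

**Alternative 3:** Ring D would be made by a pyranone-to-benzene ring transformation. The cut is at both ring bonds to the carbon that bears the aryl ester. Forward, dimethyl chelidonate A7 would be silylated to a 4-silyloxypyrylium ion, the aryl phosphoranylideneacetate A8 would add at C2, the pyran would open, and an intramolecular Wittig reaction would close ring D to give A6.
- Merits: A7 already holds both methyl esters and the ring D oxygen in the right places, only one carbon is inserted, and the hindered aryl ester is again present before the ring closes.
- Weak points: a stabilised ylide must attack a pyrylium carbon that already bears an ester. An aryl ester ylide can lose aryloxide to give a ketenylidene phosphorane. The addition, ring-opening and Wittig sequence is not an established one. The ring D silyl ether would need fluoride or acid near the end in the presence of aryl esters. The diaryl ether is again left unsolved.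
- Comparison: this road is shorter to the C–D half on paper. The chosen plan reaches 32 by reactions of known type and keeps its one demanding step for the ether linkage.

Key step: step 8

## Route

Remark: all isolated compounds are achiral; 14 and the bridged intermediate 17 form as racemates and are not isolated. fod = 6,6,7,7,8,8,8-heptafluoro-2,2-dimethyloctane-3,5-dionate.

**Step 1**
Reactants: 1 2-hydroxy-3-methoxybenzoic acid
Product: 3 2,5-dihydroxy-3-methoxybenzoic acid, via aryl sulfate 2 (not isolated)
Conditions: K2S2O8, NaOH, H2O, 0–20 °C; then HCl, 90 °C
Reagents that add atoms: potassium peroxodisulfate, [K+].[K+].[O-]S(=O)(=O)OOS(=O)(=O)[O-]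
Why: Elbs persulfate oxidation: the phenoxide is attacked by peroxodisulfate at the free para position (both ortho positions are occupied) and the aryl sulfate 2 is hydrolysed by acid, the reaction type that turns salicylic acid into gentisic acid.

**Step 2**
Reactants: 3 2,5-dihydroxy-3-methoxybenzoic acid
Product: 4 methyl 2,5-dihydroxy-3-methoxybenzoate
Conditions: MeOH, H2SO4 (cat.), reflux
Reagents that add atoms: methanol, CO
Why: Fischer esterification; the carboxyl group has only one ortho substituent and the hydroquinone is stable to acid.

**Step 3**
Reactants: 4 methyl 2,5-dihydroxy-3-methoxybenzoate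
Product: 5 methyl 5-(benzyloxy)-2-hydroxy-3-methoxybenzoate
Conditions: BnBr (1.0 equiv), K2CO3, acetone, reflux, N2
Reagents that add atoms: benzyl bromide, BrCc1ccccc1
Why: Williamson ether synthesis; the 2-hydroxyl is hydrogen-bonded to the ester carbonyl and flanked by the methoxy group, so one equivalent of benzyl bromide should alkylate the free 5-hydroxyl, as is known for gentisate esters.

**Step 4**
Reactants: 5 methyl 5-(benzyloxy)-2-hydroxy-3-methoxybenzoate; 6 trichloroethylene
Product: 7 methyl 5-(benzyloxy)-2-{[(E)-1,2-dichloroethenyl]oxy}-3-methoxybenzoate
Conditions: Cs2CO3, DMF, 70 °C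
Reagents that add atoms: none
Why: Base eliminates HCl from trichloroethylene to dichloroacetylene, to which the phenoxide adds in anti fashion to give the (E)-1,2-dichlorovinyl ether; this standard entry to ynol ethers accepts hindered phenols and esters.

**Step 5**
Reactants: 7 methyl 5-(benzyloxy)-2-{[(E)-1,2-dichloroethenyl]oxy}-3-methoxybenzoate
Product: 10 methyl 5-(benzyloxy)-2-(ethynyloxy)-3-methoxybenzoate, via chloroethynyl ether 8 (not isolated), via lithium acetylide 9 (not isolated)
Conditions: n-BuLi (2.1 equiv), THF–Et2O, −95 °C; MeOH, −95 °C
Reagents that add atoms: none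
Why: n-Butyllithium removes the vinylic proton, LiCl is lost to give the chloroalkyne 8, and chlorine–lithium exchange gives the acetylide 9, which is protonated cold (the standard dichlorovinyl ether route to terminal ynol ethers). Deprotonation and halogen–metal exchange at an sp carbon are expected to outrun addition to the ortho-substituted methyl ester at −95 °C when no excess of n-BuLi is used.

**Step 6**
Reactants: 11 tert-butyl methyl malonate; 12 2,2,6-trimethyl-4H-1,3-dioxin-4-one
Product: 15 tert-butyl 4-hydroxy-6-methyl-2-oxo-2H-pyran-3-carboxylate, via acetylketene 13 (not isolated), via acetoacetylmalonate 14 (not isolated)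
Conditions: NaH, THF, 0 °C; 12, PhMe, 110 °C; then cold 1 M HCl
Reagents that add atoms: none
Why: Thermolysis of the dioxinone releases acetone and acetylketene 13, which C-acylates the sodium malonate; the enol oxygen of the resulting 3,5-dioxo ester 14 then closes onto the methyl ester, far more accessible than the tert-butyl ester, to give the 4-hydroxy-2-pyranone (acylketene acetoacetylation followed by lactonisation).

**Step 7**
Reactants: 15 tert-butyl 4-hydroxy-6-methyl-2-oxo-2H-pyran-3-carboxylate
Product: 16 tert-butyl 4-(benzyloxy)-6-methyl-2-oxo-2H-pyran-3-carboxylate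
Conditions: BnOH, PPh3, DIAD, THF, 0 °C to rt
Reagents that add atoms: benzyl alcohol, OCc1ccccc1
Why: Mitsunobu alkylation of the acidic vinylogous carboxylic acid; 4-hydroxy-2-pyranones are known to give the 4-alkoxy-2-pyranone under these conditions, and any 2-benzyloxy-4-pyranone isomer would be removed by chromatography.

**Step 8**
Reactants: 10 methyl 5-(benzyloxy)-2-(ethynyloxy)-3-methoxybenzoate; 16 tert-butyl 4-(benzyloxy)-6-methyl-2-oxo-2H-pyran-3-carboxylate
Product: 18 tert-butyl 2-(benzyloxy)-6-[4-(benzyloxy)-2-methoxy-6-(methoxycarbonyl)phenoxy]-4-methylbenzoate, via bridged lactone 17 (not isolated)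
Conditions: 10 (1.5 equiv), Eu(fod)3 (10 mol%), PhMe (1 M), 90 to 110 °C, sealed tube
Reagents that add atoms: none
Why: The pyranone 16 is an electron-poor diene (lactone carbonyl and C3 ester, both held by the europium chelate) and the ynol ether 10 an electron-rich dienophile, so an inverse-electron-demand Diels–Alder reaction is expected; the closest known type is the cycloaddition of 3-alkoxycarbonyl-2-pyranones with ynol ethers, ynamines and ketene acetals that gives benzoates after loss of CO2. The nucleophilic terminal carbon of 10 bonds to C6, the position vinylogous to both carbonyl groups, and the oxygen-bearing carbon to C3; the addition may be concerted but asynchronous or pass through a short-lived zwitterion, and either course leads to the same bridged lactone 17. Ring B is closed by this intermolecular (4+2) cycloaddition across C3 and C6, and 17 then loses CO2 by retro-Diels–Alder reaction, which gives the aromatic ring directly without an oxidation or elimination step. No stereocentre remains in 18; the two bridgehead centres of 17 are fixed relative to each other by the bicycle and vanish with the CO2. The selectivity needed is regiochemical (aryloxy carbon next to the ester carbon, CH next to the methyl carbon), and it is secured by the polarisation of both partners: the terminal carbon of the ynol ether is its only nucleophilic carbon and C6 the only diene terminus at which the developing charge is delocalised into ester and lactone. The 4-benzyloxy and 6-methyl groups lower the reactivity of the diene, which is why chelation by Eu(fod)3, a concentrated solution and an excess of 10 are planned; an aryl ethynyl ether has no retro-ene path to a ketene and should tolerate the temperature.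

**Step 9**
Reactants: 18 tert-butyl 2-(benzyloxy)-6-[4-(benzyloxy)-2-methoxy-6-(methoxycarbonyl)phenoxy]-4-methylbenzoate
Product: 19 2-(benzyloxy)-6-[4-(benzyloxy)-2-methoxy-6-(methoxycarbonyl)phenoxy]-4-methylbenzoic acid
Conditions: TFA, CH2Cl2, 0 °C to rt
Reagents that add atoms: none
Why: Acidolysis of the tert-butyl ester by alkyl–oxygen cleavage, which the two ortho substituents do not slow; methyl ester, diaryl ether and benzyl ethers are stable to cold trifluoroacetic acid over the short time needed.

**Step 10**
Reactants: 20 orcinol (5-methylbenzene-1,3-diol)
Product: 21 1,3-bis(methoxymethoxy)-5-methylbenzene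
Conditions: MOMCl, i-Pr2NEt, CH2Cl2, 0 °C to rt
Reagents that add atoms: chloromethyl methyl ether, COCCl
Why: Standard formation of methoxymethyl ethers from a phenol with a hindered amine base; the two hydroxyls are equivalent.

**Step 11**
Reactants: 21 1,3-bis(methoxymethoxy)-5-methylbenzene
Product: 24 2,6-bis(methoxymethoxy)-4-methylphenol, via aryllithium 22 (not isolated), via arylboronate 23 (not isolated)
Conditions: n-BuLi, THF, 0 °C; B(OMe)3, −78 °C to rt; H2O2, NaOH, H2O, 0 °C
Reagents that add atoms: hydrogen peroxide, OO
Why: Directed ortho-metalation at the position between the two methoxymethoxy groups, borylation and oxidation of the carbon–boron bond give the central phenol; the sequence is standard for resorcinol bis(methoxymethyl) ethers.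

**Step 12**
Reactants: 25 3,5-dibromophenol
Product: 26 1-(benzyloxy)-3,5-dibromobenzene
Conditions: BnBr, K2CO3, DMF, rt
Reagents that add atoms: benzyl bromide, BrCc1ccccc1
Why: Williamson ether synthesis on an unhindered phenol.

**Step 13**
Reactants: 26 1-(benzyloxy)-3,5-dibromobenzene
Product: 28 4-(benzyloxy)-2,6-dibromobenzoic acid, via aryllithium 27 (not isolated)
Conditions: LDA, THF, −78 °C; CO2; then 1 M HCl
Reagents that add atoms: carbon dioxide, O=C=O
Why: LDA removes the most acidic ring proton, the one between the two bromine atoms, as in the known metalation of 1,3-dibromobenzenes to 2,6-dibromophenyllithiums; at −78 °C the aryllithium neither loses LiBr nor attacks the benzyl ether, and carboxylation gives the acid.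

**Step 14**
Reactants: 28 4-(benzyloxy)-2,6-dibromobenzoic acid; 24 2,6-bis(methoxymethoxy)-4-methylphenol
Product: 30 2,6-bis(methoxymethoxy)-4-methylphenyl 4-(benzyloxy)-2,6-dibromobenzoate, via acid chloride 29 (not isolated)
Conditions: (COCl)2, DMF (cat.), CH2Cl2, rt; then 24, NaH, THF, 0 °C to rt
Reagents that add atoms: none
Why: Acylation of a sodium phenoxide by an acid chloride; with bromine atoms and not esters beside the carbonyl group the chloride cannot cyclise to a pseudo-chloride or anhydride, and 2,6-dihalobenzoyl chlorides are known to acylate hindered phenoxides.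

**Step 15**
Reactants: 30 2,6-bis(methoxymethoxy)-4-methylphenyl 4-(benzyloxy)-2,6-dibromobenzoate
Product: 32 dimethyl 5-(benzyloxy)-2-{[2,6-bis(methoxymethoxy)-4-methylphenoxy]carbonyl}benzene-1,3-dicarboxylate, via bromo monoester 31 (not isolated)
Conditions: Pd(OAc)2 (10 mol%), Xantphos, CO (5 bar), MeOH (10 equiv), Et3N, PhMe, 90 °C
Reagents that add atoms: carbon monoxide, [C-]#[O+]; methanol, CO
Why: Palladium-catalysed methoxycarbonylation of aryl bromides (oxidative addition, CO insertion, methanolysis of the acylpalladium), for which the Xantphos system is known to accept ortho-substituted bromides; the first ester group formed makes the second C–Br bond more reactive. The aryl ester is shielded against methanolysis by its two ortho substituents.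

**Step 16**
Reactants: 32 dimethyl 5-(benzyloxy)-2-{[2,6-bis(methoxymethoxy)-4-methylphenoxy]carbonyl}benzene-1,3-dicarboxylate
Product: 33 dimethyl 5-(benzyloxy)-2-[(2,6-dihydroxy-4-methylphenoxy)carbonyl]benzene-1,3-dicarboxylate
Conditions: conc. HCl (cat.), MeOH–THF, 40 °C
Reagents that add atoms: none
Why: Acid-catalysed acetal exchange removes both methoxymethyl ethers as dimethoxymethane; methyl esters, the benzyl ether and the doubly ortho-substituted aryl ester are stable to methanolic HCl.

**Step 17**
Reactants: 19 2-(benzyloxy)-6-[4-(benzyloxy)-2-methoxy-6-(methoxycarbonyl)phenoxy]-4-methylbenzoic acid; 33 dimethyl 5-(benzyloxy)-2-[(2,6-dihydroxy-4-methylphenoxy)carbonyl]benzene-1,3-dicarboxylate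
Product: 35 dimethyl 5-(benzyloxy)-2-{[2-({2-(benzyloxy)-6-[4-(benzyloxy)-2-methoxy-6-(methoxycarbonyl)phenoxy]-4-methylbenzoyl}oxy)-6-hydroxy-4-methylphenoxy]carbonyl}benzene-1,3-dicarboxylate, via acid chloride 34 (not isolated)
Conditions: (COCl)2, DMF (cat.), CH2Cl2, 0 °C; then slow addition to 33 (2.5 equiv), Et3N, DMAP (cat.), CH2Cl2, 0 °C to rt
Reagents that add atoms: none
Why: Acylation of a phenol by an acid chloride with DMAP catalysis; the two hydroxyls of 33 are equivalent, so only mono- against bis-acylation has to be controlled, by an excess of the recoverable diol and slow addition. The hydroxyl that stays free is the ring C hydroxyl of the target, and the hindered aroyl groups are not expected to migrate under these mild conditions.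

**Step 18**
Reactants: 35 tri-O-benzyl derivative of the target
Product: 36 target
Conditions: H2 (1 atm), Pd/C, EtOAc–THF, rt
Reagents that add atoms: none
Why: Hydrogenolysis of the three aryl benzyl ethers on palladium under neutral conditions; aryl esters, methyl esters and the diaryl ether are inert, so neither acyl migration nor transesterification is triggered.

## Compound list

1 | 2-hydroxy-3-methoxybenzoic acid | COc1cccc(C(=O)O)c1O | starting material
2 | 3-carboxy-4-hydroxy-5-methoxyphenyl hydrogen sulfate (potassium salt in the flask) | COc1cc(OS(=O)(=O)O)cc(C(=O)O)c1O | intermediate (not isolated)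
3 | 2,5-dihydroxy-3-methoxybenzoic acid | COc1cc(O)cc(C(=O)O)c1O | intermediate
4 | methyl 2,5-dihydroxy-3-methoxybenzoate | COC(=O)c1cc(O)cc(OC)c1O | intermediate
5 | methyl 5-(benzyloxy)-2-hydroxy-3-methoxybenzoate | COC(=O)c1cc(OCc2ccccc2)cc(OC)c1O | intermediate
6 | trichloroethylene | ClC=C(Cl)Cl | starting material
7 | methyl 5-(benzyloxy)-2-{[(E)-1,2-dichloroethenyl]oxy}-3-methoxybenzoate | COC(=O)c1cc(OCc2ccccc2)cc(OC)c1O/C(Cl)=C\Cl | intermediate
8 | methyl 5-(benzyloxy)-2-[(chloroethynyl)oxy]-3-methoxybenzoate | COC(=O)c1cc(OCc2ccccc2)cc(OC)c1OC#CCl | intermediate (not isolated)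
9 | lithium acetylide of 10 | COC(=O)c1cc(OCc2ccccc2)cc(OC)c1OC#C[Li] | intermediate (not isolated)
10 | methyl 5-(benzyloxy)-2-(ethynyloxy)-3-methoxybenzoate | COC(=O)c1cc(OCc2ccccc2)cc(OC)c1OC#C | intermediate
11 | tert-butyl methyl malonate | COC(=O)CC(=O)OC(C)(C)C | starting material
12 | 2,2,6-trimethyl-4H-1,3-dioxin-4-one | CC1=CC(=O)OC(C)(C)O1 | starting material
13 | acetylketene (3-oxobut-1-en-1-one) | CC(=O)C=C=O | intermediate (not isolated)
14 | 1-tert-butyl 3-methyl 2-(3-oxobutanoyl)propanedioate (racemic, enolisable, drawn as keto form) | COC(=O)C(C(=O)CC(C)=O)C(=O)OC(C)(C)C | intermediate (not isolated)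
15 | tert-butyl 4-hydroxy-6-methyl-2-oxo-2H-pyran-3-carboxylate | Cc1cc(O)c(C(=O)OC(C)(C)C)c(=O)o1 | intermediate
16 | tert-butyl 4-(benzyloxy)-6-methyl-2-oxo-2H-pyran-3-carboxylate | Cc1cc(OCc2ccccc2)c(C(=O)OC(C)(C)C)c(=O)o1 | intermediate
17 | bridged lactone: tert-butyl 8-(benzyloxy)-5-[4-(benzyloxy)-2-methoxy-6-(methoxycarbonyl)phenoxy]-1-methyl-3-oxo-2-oxabicyclo[2.2.2]octa-5,7-diene-4-carboxylate (racemic, bridgeheads fixed by the bicycle) | CC12OC(=O)C(C(=O)OC(C)(C)C)(C(OCc3ccccc3)=C1)C(Oc4c(OC)cc(OCc5ccccc5)cc4C(=O)OC)=C2 | intermediate (not isolated)
18 | tert-butyl 2-(benzyloxy)-6-[4-(benzyloxy)-2-methoxy-6-(methoxycarbonyl)phenoxy]-4-methylbenzoate | COC(=O)c1cc(OCc2ccccc2)cc(OC)c1Oc1cc(C)cc(OCc2ccccc2)c1C(=O)OC(C)(C)C | intermediate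
19 | 2-(benzyloxy)-6-[4-(benzyloxy)-2-methoxy-6-(methoxycarbonyl)phenoxy]-4-methylbenzoic acid | COC(=O)c1cc(OCc2ccccc2)cc(OC)c1Oc1cc(C)cc(OCc2ccccc2)c1C(=O)O | intermediate
20 | orcinol (5-methylbenzene-1,3-diol) | Cc1cc(O)cc(O)c1 | starting material
21 | 1,3-bis(methoxymethoxy)-5-methylbenzene | COCOc1cc(C)cc(OCOC)c1 | intermediate
22 | [2,6-bis(methoxymethoxy)-4-methylphenyl]lithium | [Li]c1c(OCOC)cc(C)cc1OCOC | intermediate (not isolated)
23 | dimethyl [2,6-bis(methoxymethoxy)-4-methylphenyl]boronate | COB(OC)c1c(OCOC)cc(C)cc1OCOC | intermediate (not isolated)
24 | 2,6-bis(methoxymethoxy)-4-methylphenol | COCOc1cc(C)cc(OCOC)c1O | intermediate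
25 | 3,5-dibromophenol | Oc1cc(Br)cc(Br)c1 | starting material
26 | 1-(benzyloxy)-3,5-dibromobenzene | Brc1cc(Br)cc(OCc2ccccc2)c1 | intermediate
27 | [4-(benzyloxy)-2,6-dibromophenyl]lithium | [Li]c1c(Br)cc(OCc2ccccc2)cc1Br | intermediate (not isolated)
28 | 4-(benzyloxy)-2,6-dibromobenzoic acid | OC(=O)c1c(Br)cc(OCc2ccccc2)cc1Br | intermediate
29 | 4-(benzyloxy)-2,6-dibromobenzoyl chloride | ClC(=O)c1c(Br)cc(OCc2ccccc2)cc1Br | intermediate (not isolated)
30 | 2,6-bis(methoxymethoxy)-4-methylphenyl 4-(benzyloxy)-2,6-dibromobenzoate | COCOc1cc(C)cc(OCOC)c1OC(=O)c1c(Br)cc(OCc2ccccc2)cc1Br | intermediate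
31 | methyl 5-(benzyloxy)-2-{[2,6-bis(methoxymethoxy)-4-methylphenoxy]carbonyl}-3-bromobenzoate | COCOc1cc(C)cc(OCOC)c1OC(=O)c1c(Br)cc(OCc2ccccc2)cc1C(=O)OC | intermediate (not isolated)
32 | dimethyl 5-(benzyloxy)-2-{[2,6-bis(methoxymethoxy)-4-methylphenoxy]carbonyl}benzene-1,3-dicarboxylate | COCOc1cc(C)cc(OCOC)c1OC(=O)c1c(C(=O)OC)cc(OCc2ccccc2)cc1C(=O)OC | intermediate
33 | dimethyl 5-(benzyloxy)-2-[(2,6-dihydroxy-4-methylphenoxy)carbonyl]benzene-1,3-dicarboxylate | Cc1cc(O)c(OC(=O)c2c(C(=O)OC)cc(OCc3ccccc3)cc2C(=O)OC)c(O)c1 | intermediate
34 | 2-(benzyloxy)-6-[4-(benzyloxy)-2-methoxy-6-(methoxycarbonyl)phenoxy]-4-methylbenzoyl chloride | COC(=O)c1cc(OCc2ccccc2)cc(OC)c1Oc1cc(C)cc(OCc2ccccc2)c1C(=O)Cl | intermediate (not isolated)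
35 | tri-O-benzyl derivative of the target | COC(=O)c1cc(OCc2ccccc2)cc(OC)c1Oc1cc(C)cc(OCc2ccccc2)c1C(=O)Oc1cc(C)cc(O)c1OC(=O)c1c(C(=O)OC)cc(OCc2ccccc2)cc1C(=O)OC | intermediate
36 | target | COC(=O)c1cc(O)cc(OC)c1Oc1cc(C)cc(O)c1C(=O)Oc1cc(C)cc(O)c1OC(=O)c1c(C(=O)OC)cc(O)cc1C(=O)OC | target

## Step count and risks

Total: 18 steps. Longest linear sequence: 9 steps (1, 2, 3, 4, 5, 8, 9, 17, 18). The branches are 6–7 (pyranone), 10–11 (ring C phenol) and 12–16 (ring D and the C–D ester).

**Step 8 (key step).** The most likely failure is a cycloaddition too slow for the lifetime of the ynol ether: the 4-benzyloxy and 6-methyl groups deactivate the diene, and 10 may be consumed by oligomerisation or hydration first. Attack of the alkyne at C4 of the pyranone instead of C6 is a second possible course. The fallback gives up the cycloaddition, sets out from 5 and returns at 19. Commercial 2,6-difluoro-4-methylbenzaldehyde is treated with benzyl alcohol and NaH to replace one fluorine, giving 2-(benzyloxy)-6-fluoro-4-methylbenzaldehyde F1. The phenoxide of 5 (K2CO3, DMA, heat) then displaces the remaining fluorine ortho to the aldehyde to give methyl 5-(benzyloxy)-2-[3-(benzyloxy)-2-formyl-5-methylphenoxy]-3-methoxybenzoate F2. Pinnick oxidation (NaClO2, NaH2PO4, 2-methylbut-2-ene) of F2 gives the acid 19 directly.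

**Step 5.** The most likely failure is addition of n-butyllithium to the ring A methyl ester in competition with metalation and chlorine–lithium exchange. The fallback avoids alkyllithium, sets out from 5 and returns at 10. The phenol is vinylated by Chan–Lam coupling with the 2,4,6-trivinylcyclotriboroxane–pyridine complex (Cu(OAc)2, pyridine, CH2Cl2, air) to give methyl 5-(benzyloxy)-2-(ethenyloxy)-3-methoxybenzoate F3. Bromine is added at −78 °C to give methyl 5-(benzyloxy)-2-(1,2-dibromoethoxy)-3-methoxybenzoate F4, and double dehydrobromination with LDA at −78 °C, a base that spares a benzoate ester, gives 10.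

**Step 17.** The most likely failures are bis-acylation of the diol, slow reaction between two hindered partners that would call for forcing conditions, and with those a shift of the ring D acyl group to the neighbouring free oxygen. The fallback moves the statistical step to the cheaper fragment, sets out from 33 and returns at 36. One hydroxyl of 33 is benzylated under Mitsunobu conditions (BnOH, PPh3, DIAD) to give dimethyl 5-(benzyloxy)-2-{[2-(benzyloxy)-6-hydroxy-4-methylphenoxy]carbonyl}benzene-1,3-dicarboxylate F5. Its single remaining hydroxyl is acylated with 34, now without risk of over-acylation, to give the tetra-O-benzyl derivative F6 of the target, and hydrogenolysis of all four benzyl ethers gives 36.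

**Step 15.** The most likely failures are incomplete carbonylation at the second bromide, reductive loss of bromine, and methanolysis of the aryl ester under the basic methanolic conditions. The fallback installs the methyl esters before the aryl ester, sets out from 26 and returns at 32. The aryllithium from 26 and LDA is trapped with Boc2O to give tert-butyl 4-(benzyloxy)-2,6-dibromobenzoate F7. Double methoxycarbonylation under the conditions of step 15 gives 2-tert-butyl 1,3-dimethyl 5-(benzyloxy)benzene-1,2,3-tricarboxylate F8, and trifluoroacetic acid gives 4-(benzyloxy)-2,6-bis(methoxycarbonyl)benzoic acid F9. Its acid chloride is then coupled with the sodium phenoxide of 24 to give 32.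

**Step 1.** The most likely failure is low conversion together with further oxidation of the electron-rich hydroquinone by persulfate. The fallback sets out from 1 and returns at 4. Fischer esterification gives methyl 2-hydroxy-3-methoxybenzoate F10, Duff formylation (hexamethylenetetramine, TFA) at the only free position para to the hydroxyl gives methyl 5-formyl-2-hydroxy-3-methoxybenzoate F11, and Dakin oxidation (H2O2, then mild methanolysis of the aryl formate) gives 4.

## Further compounds

F1 | step 8 | 2-(benzyloxy)-6-fluoro-4-methylbenzaldehyde | O=Cc1c(F)cc(C)cc1OCc1ccccc1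
F2 | step 8 | methyl 5-(benzyloxy)-2-[3-(benzyloxy)-2-formyl-5-methylphenoxy]-3-methoxybenzoate | COC(=O)c1cc(OCc2ccccc2)cc(OC)c1Oc1cc(C)cc(OCc2ccccc2)c1C=O
F3 | step 5 | methyl 5-(benzyloxy)-2-(ethenyloxy)-3-methoxybenzoate | COC(=O)c1cc(OCc2ccccc2)cc(OC)c1OC=C
F4 | step 5 | methyl 5-(benzyloxy)-2-(1,2-dibromoethoxy)-3-methoxybenzoate (racemic) | COC(=O)c1cc(OCc2ccccc2)cc(OC)c1OC(Br)CBr
F5 | step 17 | dimethyl 5-(benzyloxy)-2-{[2-(benzyloxy)-6-hydroxy-4-methylphenoxy]carbonyl}benzene-1,3-dicarboxylate | Cc1cc(O)c(OC(=O)c2c(C(=O)OC)cc(OCc3ccccc3)cc2C(=O)OC)c(OCc4ccccc4)c1
F6 | step 17 | tetra-O-benzyl derivative of the target | COC(=O)c1cc(OCc2ccccc2)cc(OC)c1Oc1cc(C)cc(OCc2ccccc2)c1C(=O)Oc1cc(C)cc(OCc2ccccc2)c1OC(=O)c1c(C(=O)OC)cc(OCc2ccccc2)cc1C(=O)OC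
F7 | step 15 | tert-butyl 4-(benzyloxy)-2,6-dibromobenzoate | CC(C)(C)OC(=O)c1c(Br)cc(OCc2ccccc2)cc1Br
F8 | step 15 | 2-tert-butyl 1,3-dimethyl 5-(benzyloxy)benzene-1,2,3-tricarboxylate | COC(=O)c1cc(OCc2ccccc2)cc(C(=O)OC)c1C(=O)OC(C)(C)C
F9 | step 15 | 4-(benzyloxy)-2,6-bis(methoxycarbonyl)benzoic acid | COC(=O)c1cc(OCc2ccccc2)cc(C(=O)OC)c1C(=O)O
F10 | step 1 | methyl 2-hydroxy-3-methoxybenzoate | COC(=O)c1cccc(OC)c1O
F11 | step 1 | methyl 5-formyl-2-hydroxy-3-methoxybenzoate | COC(=O)c1cc(C=O)cc(OC)c1O
A1 | alternative 1 | dimethyl 5-(benzyloxy)-2-{[2,6-bis(methoxymethoxy)-4-methylphenoxy]carbonyl}benzene-1,3-dicarboxylate (identical with 32) | COC(=O)c1cc(OCc2ccccc2)cc(C(=O)OC)c1C(=O)Oc1c(OCOC)cc(C)cc1OCOC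
A2 | alternative 1 | 2-[2,6-bis(methoxymethoxy)-4-methylphenyl] 1,3-dimethyl (E)-prop-1-ene-1,2,3-tricarboxylate | COC(=O)/C=C(/C(=O)Oc1c(OCOC)cc(C)cc1OCOC)CC(=O)OC
A3 | alternative 1 | 2-(benzyloxy)-1,3-bis(dimethylamino)trimethinium hexafluorophosphate (delocalised cation) | CN(C)C=C(OCc1ccccc1)C=[N+](C)C.F[P-](F)(F)(F)(F)F
A4 | alternative 2 | tert-butyl 2-(benzyloxy)-6-[4-hydroxy-2-methoxy-6-(methoxycarbonyl)phenoxy]-4-methylbenzoate | COC(=O)c1cc(O)cc(OC)c1Oc1cc(C)cc(OCc2ccccc2)c1C(=O)OC(C)(C)C
A5 | alternative 2 | tert-butyl 2-(benzyloxy)-6-({2-methoxy-1-[1-(methoxycarbonyl)ethenyl]-4-oxocyclobut-2-en-1-yl}oxy)-4-methylbenzoate (racemic) | COC(=O)C(=C)C1(Oc2cc(C)cc(OCc3ccccc3)c2C(=O)OC(C)(C)C)C(=O)C=C1OC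
A6 | alternative 3 | dimethyl 2-{[2,6-bis(benzyloxy)-4-methylphenoxy]carbonyl}-5-[(tert-butyldimethylsilyl)oxy]benzene-1,3-dicarboxylate | COC(=O)c1cc(O[Si](C)(C)C(C)(C)C)cc(C(=O)OC)c1C(=O)Oc1c(OCc2ccccc2)cc(C)cc1OCc1ccccc1
A7 | alternative 3 | dimethyl 4-oxo-4H-pyran-2,6-dicarboxylate (dimethyl chelidonate) | COC(=O)c1cc(=O)cc(C(=O)OC)o1
A8 | alternative 3 | 2,6-bis(benzyloxy)-4-methylphenyl (triphenyl-λ5-phosphanylidene)acetate | O=C(C=P(c1ccccc1)(c1ccccc1)c1ccccc1)Oc1c(OCc2ccccc2)cc(C)cc1OCc1ccccc1
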